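The exocyclic CH2–C1 bond of the cyclohexene is cut as a Morita–Baylis–Hillman bond. The key step exploits the position of ring carbon C1 between the C1=C2 alkene and the C6 carbinol: with C6 raised to a ketone, C1 is the α-carbon of a cyclohexenone and takes up formaldehyde directly under amine catalysis, without prefunctionalisation. The precursor is a D-mannose-derived enone in which sugar C2, C3 and C4 have become ring C5, C4 and C3 (C5 already benzoylated, O3/O4 locked in a trans-fused butane-2,3-diacetal); the axial C5 benzoate later steers hydride onto C6 from the opposite face.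

Key step: step 8

Remark: locants C1–C6 in the explanations are those of the target ring (C1 bears the exocyclic CH2, C2 is the vinyl CH, C3 and C4 carry the free hydroxyls, C5 the benzoate, C6 the hydroxyl next to C1). Systematic names of intermediates carry their own locants. Formalin is taken as the formaldehyde source.

Step 1
Reactants: 1 methyl α-D-mannopyranoside
Product: 2 methyl 3,4-O-[(2S,3S)-2,3-dimethoxybutane-2,3-diyl]-α-D-mannopyranoside
Conditions: butane-2,3-dione, CH(OMe)3, CSA (cat.), MeOH, reflux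
Reagents that add atoms: butane-2,3-dione CC(=O)C(C)=O; trimethyl orthoformate COC(OC)OC (methoxy groups, interchangeable with the solvent methanol CO)
Why: Butane-2,3-diacetal formation under thermodynamic control picks the trans-diequatorial 3,4-diol (trans-fused 1,4-dioxane chair, both methoxy groups axial by the anomeric effect, which sets the two acetal carbons as S,S), leaving O2 and O6 free.

Step 2
Reactants: 2 methyl 3,4-O-[(2S,3S)-2,3-dimethoxybutane-2,3-diyl]-α-D-mannopyranoside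
Product: 3 methyl 6-deoxy-6-iodo-3,4-O-[(2S,3S)-2,3-dimethoxybutane-2,3-diyl]-α-D-mannopyranoside
Conditions: I2, PPh3, imidazole, THF, 65 °C
Reagents that add atoms: iodine II
Why: Garegg–Samuelsson (Appel-type) iodination should displace only the primary 6-hydroxyl, the axial 2-hydroxyl next to the acetal being too hindered for the phosphonium pathway.

Step 3
Reactants: 3 methyl 6-deoxy-6-iodo-3,4-O-[(2S,3S)-2,3-dimethoxybutane-2,3-diyl]-α-D-mannopyranoside
Product: 4 methyl 2-O-benzoyl-6-deoxy-6-iodo-3,4-O-[(2S,3S)-2,3-dimethoxybutane-2,3-diyl]-α-D-mannopyranoside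
Conditions: BzCl, pyridine, DMAP (cat.), CH2Cl2, 0 °C to rt
Reagents that add atoms: benzoyl chloride O=C(Cl)c1ccccc1
Why: DMAP-catalysed acylation of the single remaining hydroxyl installs, on sugar C2, the benzoate that becomes the C5 ester of the target.

Step 4
Reactants: 4 methyl 2-O-benzoyl-6-deoxy-6-iodo-3,4-O-[(2S,3S)-2,3-dimethoxybutane-2,3-diyl]-α-D-mannopyranoside
Product: 5 2-O-benzoyl-5,6-dideoxy-3,4-O-[(2S,3S)-2,3-dimethoxybutane-2,3-diyl]-D-lyxo-hex-5-enose (open-chain 5-enal, used crude)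
Conditions: activated Zn dust, THF/H2O 9:1, sonication, 40 °C
Reagents that add atoms: none
Why: Bernet–Vasella reductive fragmentation: zinc inserts into the C6–I bond and the organozinc expels the ring oxygen, unmasking sugar C1 as the aldehyde and C5=C6 as a vinyl group while the stereocentres C2–C4 and the benzoate are untouched.

Step 5
Reactants: 5 2-O-benzoyl-5,6-dideoxy-3,4-O-[(2S,3S)-2,3-dimethoxybutane-2,3-diyl]-D-lyxo-hex-5-enose, 6 vinylmagnesium bromide
Product: 7 (3RS,4R,5S,6R)-4-O-benzoyl-5,6-O-[(2S,3S)-2,3-dimethoxybutane-2,3-diyl]octa-1,7-diene-3,4,5,6-tetrol (both C3 epimers)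
Conditions: CH2=CHMgBr (1.2 equiv), THF, −78 °C; pH 7 buffer quench at −78 °C
Reagents that add atoms: vinylmagnesium bromide C=C[Mg]Br
Why: Grignard 1,2-addition, in which the aldehyde should react far faster than the benzoate at −78 °C; the configuration of the new carbinol is irrelevant because it is oxidised in step 7.

Step 6
Reactants: 7 (3RS,4R,5S,6R)-4-O-benzoyl-5,6-O-[(2S,3S)-2,3-dimethoxybutane-2,3-diyl]octa-1,7-diene-3,4,5,6-tetrol
Product: 8 (1RS,4R,5S,6R)-6-O-benzoyl-4,5-O-[(2S,3S)-2,3-dimethoxybutane-2,3-diyl]cyclohex-2-ene-1,4,5,6-tetrol (both C1 epimers)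
Conditions: (H2IMes)(PCy3)Cl2Ru=CHPh (second-generation Grubbs catalyst, 5 mol %), CH2Cl2, 40 °C
Reagents that add atoms: none
Why: Ring-closing metathesis of the two terminal vinyl groups should close the six-membered carbocycle, trans-fused to the dioxane, with loss of ethylene; both carbinol epimers cyclise.

Step 7
Reactants: 8 (1RS,4R,5S,6R)-6-O-benzoyl-4,5-O-[(2S,3S)-2,3-dimethoxybutane-2,3-diyl]cyclohex-2-ene-1,4,5,6-tetrol
Product: 9 (4R,5S,6S)-6-(benzoyloxy)-4,5-[(2S,3S)-2,3-dimethoxybutane-2,3-diyldioxy]cyclohex-2-en-1-one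
Conditions: Dess–Martin periodinane, CH2Cl2, 0 °C to rt
Reagents that add atoms: none
Why: Dess–Martin oxidation of the allylic alcohol converges both epimers on one enone under non-basic conditions that should not epimerise the benzoyloxy-bearing α′ carbon.

Step 8
Reactants: 9 (4R,5S,6S)-6-(benzoyloxy)-4,5-[(2S,3S)-2,3-dimethoxybutane-2,3-diyldioxy]cyclohex-2-en-1-one, 10 formaldehyde
Product: 11 (4R,5S,6S)-6-(benzoyloxy)-2-(hydroxymethyl)-4,5-[(2S,3S)-2,3-dimethoxybutane-2,3-diyldioxy]cyclohex-2-en-1-one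
Conditions: 37% aq. HCHO (5 equiv), DMAP (0.3 equiv), THF/H2O 3:1, rt
Reagents that add atoms: formaldehyde C=O
Why: Morita–Baylis–Hillman hydroxymethylation: DMAP adds reversibly to the enone β-carbon (C2), the resulting C6–C1 enolate attacks formaldehyde through C1, and proton transfer followed by E1cB loss of DMAP restores the C1=C2 double bond, now carrying the CH2OH group. The closest known reaction type is the amine-catalysed Baylis–Hillman reaction of cyclohex-2-enones, oxygenated ones included, with aqueous formaldehyde. No ring is closed and no stereocentre is created; C3, C4 and C5 are spectators. The selectivity needed is C–C bond formation at C1 in preference to enolisation toward C5 (epimerisation, or β-elimination of O4 and aromatisation) and to benzoate cleavage. The trans-fused diacetal locks the half-chair so that the C5 benzoate is axial and H5 lies near the carbonyl plane, which makes α′ deprotonation stereoelectronically slow; O4 is a poor acetal leaving group and DMAP is a weak base. Formaldehyde, non-enolisable and very electrophilic, keeps the aldol step fast relative to these pathways.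

Step 9
Reactants: 11 (4R,5S,6S)-6-(benzoyloxy)-2-(hydroxymethyl)-4,5-[(2S,3S)-2,3-dimethoxybutane-2,3-diyldioxy]cyclohex-2-en-1-one
Product: 12 [(3R,4S,5S)-5-(benzoyloxy)-3,4-[(2S,3S)-2,3-dimethoxybutane-2,3-diyldioxy]-6-oxocyclohex-1-en-1-yl]methyl benzoate
Conditions: BzCl, pyridine, CH2Cl2, 0 °C
Reagents that add atoms: benzoyl chloride O=C(Cl)c1ccccc1
Why: Acylation of the primary allylic hydroxyl with benzoyl chloride and pyridine (no stronger nucleophilic amine, which could displace the Baylis–Hillman ester by an SN2′ path) gives the second benzoate of the target.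

Step 10
Reactants: 12 [(3R,4S,5S)-5-(benzoyloxy)-3,4-[(2S,3S)-2,3-dimethoxybutane-2,3-diyldioxy]-6-oxocyclohex-1-en-1-yl]methyl benzoate
Product: 13 [(3R,4S,5R,6R)-5-(benzoyloxy)-6-hydroxy-3,4-[(2S,3S)-2,3-dimethoxybutane-2,3-diyldioxy]cyclohex-1-en-1-yl]methyl benzoate
Conditions: NaBH4, CeCl3·7H2O, MeOH, −78 °C
Reagents that add atoms: none
Why: Luche 1,2-reduction, in which the small hydride should attack the cerium-activated carbonyl on the face anti to the axial C5 benzoate (axial attack on the locked half-chair, also the Felkin–Anh sense), placing the new C6 hydroxyl cis to the C5 benzoate (6R).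

Step 11
Reactants: 13 [(3R,4S,5R,6R)-5-(benzoyloxy)-6-hydroxy-3,4-[(2S,3S)-2,3-dimethoxybutane-2,3-diyldioxy]cyclohex-1-en-1-yl]methyl benzoate
Product: 14 [(3R,4S,5R,6R)-5-(benzoyloxy)-3,4,6-trihydroxycyclohex-1-en-1-yl]methyl benzoate
Conditions: TFA/H2O 9:1, 0 °C to rt
Reagents that add atoms: none
Why: Acid hydrolysis of the butane-2,3-diacetal should release the 3,4-diol and leave both benzoates in place, acyl migration being slow under cold acidic conditions.

Compound list
1 | methyl α-D-mannopyranoside | CO[C@@H]1[C@@H](O)[C@@H](O)[C@H](O)[C@@H](CO)O1 | starting material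
2 | methyl 3,4-O-[(2S,3S)-2,3-dimethoxybutane-2,3-diyl]-α-D-mannopyranoside | CO[C@@H]1[C@@H](O)[C@H]2O[C@](C)(OC)[C@@](C)(OC)O[C@@H]2[C@@H](CO)O1 | intermediate
3 | methyl 6-deoxy-6-iodo-3,4-O-[(2S,3S)-2,3-dimethoxybutane-2,3-diyl]-α-D-mannopyranoside | CO[C@@H]1[C@@H](O)[C@H]2O[C@](C)(OC)[C@@](C)(OC)O[C@@H]2[C@@H](CI)O1 | intermediate
4 | methyl 2-O-benzoyl-6-deoxy-6-iodo-3,4-O-[(2S,3S)-2,3-dimethoxybutane-2,3-diyl]-α-D-mannopyranoside | CO[C@@H]1[C@@H](OC(=O)c3ccccc3)[C@H]2O[C@](C)(OC)[C@@](C)(OC)O[C@@H]2[C@@H](CI)O1 | intermediate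
5 | 2-O-benzoyl-5,6-dideoxy-3,4-O-[(2S,3S)-2,3-dimethoxybutane-2,3-diyl]-D-lyxo-hex-5-enose | O=C[C@@H](OC(=O)c1ccccc1)[C@H]1O[C@](C)(OC)[C@@](C)(OC)O[C@@H]1C=C | intermediate
6 | vinylmagnesium bromide | C=C[Mg]Br | starting material
7 | (3RS,4R,5S,6R)-4-O-benzoyl-5,6-O-[(2S,3S)-2,3-dimethoxybutane-2,3-diyl]octa-1,7-diene-3,4,5,6-tetrol (C3 epimers) | C=CC(O)[C@@H](OC(=O)c1ccccc1)[C@H]1O[C@](C)(OC)[C@@](C)(OC)O[C@@H]1C=C | intermediate
8 | (1RS,4R,5S,6R)-6-O-benzoyl-4,5-O-[(2S,3S)-2,3-dimethoxybutane-2,3-diyl]cyclohex-2-ene-1,4,5,6-tetrol (C1 epimers) | OC1[C@@H](OC(=O)c2ccccc2)[C@H]2O[C@](C)(OC)[C@@](C)(OC)O[C@@H]2C=C1 | intermediate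
9 | (4R,5S,6S)-6-(benzoyloxy)-4,5-[(2S,3S)-2,3-dimethoxybutane-2,3-diyldioxy]cyclohex-2-en-1-one | O=C1[C@@H](OC(=O)c2ccccc2)[C@H]2O[C@](C)(OC)[C@@](C)(OC)O[C@@H]2C=C1 | intermediate
10 | formaldehyde | C=O | starting material
11 | (4R,5S,6S)-6-(benzoyloxy)-2-(hydroxymethyl)-4,5-[(2S,3S)-2,3-dimethoxybutane-2,3-diyldioxy]cyclohex-2-en-1-one | O=C1[C@@H](OC(=O)c2ccccc2)[C@H]2O[C@](C)(OC)[C@@](C)(OC)O[C@@H]2C=C1CO | intermediate
12 | [(3R,4S,5S)-5-(benzoyloxy)-3,4-[(2S,3S)-2,3-dimethoxybutane-2,3-diyldioxy]-6-oxocyclohex-1-en-1-yl]methyl benzoate | O=C1[C@@H](OC(=O)c2ccccc2)[C@H]2O[C@](C)(OC)[C@@](C)(OC)O[C@@H]2C=C1COC(=O)c1ccccc1 | intermediate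
13 | [(3R,4S,5R,6R)-5-(benzoyloxy)-6-hydroxy-3,4-[(2S,3S)-2,3-dimethoxybutane-2,3-diyldioxy]cyclohex-1-en-1-yl]methyl benzoate | O[C@H]1[C@@H](OC(=O)c2ccccc2)[C@H]2O[C@](C)(OC)[C@@](C)(OC)O[C@@H]2C=C1COC(=O)c1ccccc1 | intermediate
14 | [(3R,4S,5R,6R)-5-(benzoyloxy)-3,4,6-trihydroxycyclohex-1-en-1-yl]methyl benzoate | O=C(OCC1=C[C@@H](O)[C@H](O)[C@H](OC(=O)c2ccccc2)[C@@H]1O)c1ccccc1 | target

Total step count: 11. Longest linear sequence: 11 steps (from 1).

Steps most likely to fail

Step 8 (key step). Under the nucleophilic amine in aqueous medium the enone may enolise toward C5 (epimerisation of the axial benzoate, or β-elimination of the acetal oxygen with aromatisation), or the benzoate may be cleaved, before the slow aldol step takes place. The fallback replaces the enolate process by a neutral palladium coupling that forms the same CH2–C1 bond. It sets out from 9: α-iodination (I2, pyridine, CH2Cl2, 0 °C to rt) should give (4R,5S,6S)-6-(benzoyloxy)-2-iodo-4,5-[(2S,3S)-2,3-dimethoxybutane-2,3-diyldioxy]cyclohex-2-en-1-one F1. Stille coupling of this iodide with (tributylstannyl)methanol (Pd(PPh3)4, CuI, dioxane, 80 °C) then comes back to the route at 11.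

Step 5. The vinyl Grignard reagent may attack the benzoate, the magnesium alkoxide may take over the neighbouring benzoyl group (acyl migration), or the basic reagent may enolise the α-benzoyloxy aldehyde with β-elimination. The fallback carries sugar O2 as a silyl ether through the ring construction and sets out from 3.
- Silylation (TBSOTf, 2,6-lutidine, CH2Cl2, 0 °C) should give methyl 2-O-(tert-butyldimethylsilyl)-6-deoxy-6-iodo-3,4-O-[(2S,3S)-2,3-dimethoxybutane-2,3-diyl]-α-D-mannopyranoside F2.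
- Zinc fragmentation as in step 4 gives 2-O-(tert-butyldimethylsilyl)-5,6-dideoxy-3,4-O-[(2S,3S)-2,3-dimethoxybutane-2,3-diyl]-D-lyxo-hex-5-enose F3.
- Vinylmagnesium bromide 6 adds to give (3RS,4R,5S,6R)-4-O-(tert-butyldimethylsilyl)-5,6-O-[(2S,3S)-2,3-dimethoxybutane-2,3-diyl]octa-1,7-diene-3,4,5,6-tetrol F4.
- Ring-closing metathesis as in step 6 gives (1RS,4R,5S,6R)-6-O-(tert-butyldimethylsilyl)-4,5-O-[(2S,3S)-2,3-dimethoxybutane-2,3-diyl]cyclohex-2-ene-1,4,5,6-tetrol F5.
- Dess–Martin oxidation gives (4R,5S,6S)-6-(tert-butyldimethylsilyloxy)-4,5-[(2S,3S)-2,3-dimethoxybutane-2,3-diyldioxy]cyclohex-2-en-1-one F6.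
- Desilylation (HF·pyridine, THF, 0 °C) gives (4R,5R,6S)-6-hydroxy-4,5-[(2S,3S)-2,3-dimethoxybutane-2,3-diyldioxy]cyclohex-2-en-1-one F7.
- Benzoylation (BzCl, pyridine, CH2Cl2, 0 °C) comes back to the route at 9.

Step 10. Hydride may add in conjugate fashion and expel the allylic benzoate (giving an exo-methylene ketone), or facial selectivity may erode with the ester-bearing side chain in place. The fallback reduces before the primary ester is introduced and sets out from 11. Luche reduction (NaBH4, CeCl3·7H2O, MeOH, −78 °C) should give (1R,4R,5S,6R)-6-(benzoyloxy)-2-(hydroxymethyl)-4,5-[(2S,3S)-2,3-dimethoxybutane-2,3-diyldioxy]cyclohex-2-en-1-ol F8, with no allylic leaving group and the same axial-benzoate control. Selective benzoylation of the primary allylic hydroxyl (BzCl 1.05 equiv, 2,4,6-collidine, CH2Cl2, −40 °C) comes back to the route at 13.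

Further compounds
F1 | step 8 | (4R,5S,6S)-6-(benzoyloxy)-2-iodo-4,5-[(2S,3S)-2,3-dimethoxybutane-2,3-diyldioxy]cyclohex-2-en-1-one | O=C1[C@@H](OC(=O)c2ccccc2)[C@H]2O[C@](C)(OC)[C@@](C)(OC)O[C@@H]2C=C1I
F2 | step 5 | methyl 2-O-(tert-butyldimethylsilyl)-6-deoxy-6-iodo-3,4-O-[(2S,3S)-2,3-dimethoxybutane-2,3-diyl]-α-D-mannopyranoside | CO[C@@H]1[C@@H](O[Si](C)(C)C(C)(C)C)[C@H]2O[C@](C)(OC)[C@@](C)(OC)O[C@@H]2[C@@H](CI)O1
F3 | step 5 | 2-O-(tert-butyldimethylsilyl)-5,6-dideoxy-3,4-O-[(2S,3S)-2,3-dimethoxybutane-2,3-diyl]-D-lyxo-hex-5-enose | O=C[C@@H](O[Si](C)(C)C(C)(C)C)[C@H]1O[C@](C)(OC)[C@@](C)(OC)O[C@@H]1C=C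
F4 | step 5 | (3RS,4R,5S,6R)-4-O-(tert-butyldimethylsilyl)-5,6-O-[(2S,3S)-2,3-dimethoxybutane-2,3-diyl]octa-1,7-diene-3,4,5,6-tetrol | C=CC(O)[C@@H](O[Si](C)(C)C(C)(C)C)[C@H]1O[C@](C)(OC)[C@@](C)(OC)O[C@@H]1C=C
F5 | step 5 | (1RS,4R,5S,6R)-6-O-(tert-butyldimethylsilyl)-4,5-O-[(2S,3S)-2,3-dimethoxybutane-2,3-diyl]cyclohex-2-ene-1,4,5,6-tetrol | OC1[C@@H](O[Si](C)(C)C(C)(C)C)[C@H]2O[C@](C)(OC)[C@@](C)(OC)O[C@@H]2C=C1
F6 | step 5 | (4R,5S,6S)-6-(tert-butyldimethylsilyloxy)-4,5-[(2S,3S)-2,3-dimethoxybutane-2,3-diyldioxy]cyclohex-2-en-1-one | O=C1[C@@H](O[Si](C)(C)C(C)(C)C)[C@H]2O[C@](C)(OC)[C@@](C)(OC)O[C@@H]2C=C1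
F7 | step 5 | (4R,5R,6S)-6-hydroxy-4,5-[(2S,3S)-2,3-dimethoxybutane-2,3-diyldioxy]cyclohex-2-en-1-one | O=C1[C@@H](O)[C@H]2O[C@](C)(OC)[C@@](C)(OC)O[C@@H]2C=C1
F8 | step 10 | (1R,4R,5S,6R)-6-(benzoyloxy)-2-(hydroxymethyl)-4,5-[(2S,3S)-2,3-dimethoxybutane-2,3-diyldioxy]cyclohex-2-en-1-ol | O[C@H]1[C@@H](OC(=O)c2ccccc2)[C@H]2O[C@](C)(OC)[C@@](C)(OC)O[C@@H]2C=C1CO
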